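The readings come from a simulation with constants of no real substance; scatter was added.

**Small leftover.** What remains of the catalyst after the impurity has taken its share is what your flask runs on, so I can't share your hunch that 21 µM of impurity is too little to matter. Against c(left-handed substrate) it is indeed 1.05%, but the catalyst is charged at only 62 µM.

all flasks: left-handed substrate 0.0020 M; right-handed substrate 0.0020 M; impurity 21 µM

|  | partner | precatalyst | remark | time |
|---|---|---|---|---|
| cedar | 1.1 mM | 62 µM | run made earlier |  |
| maple | 4.4 mM | 62 µM | run made earlier |  |
| ash | 2.2 mM | 93 µM | run made earlier |  |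
| flask | 2.20 mM | 62 µM |  | 8.0 min |

| run | time / min | left-handed substrate / % | right-handed substrate / % | left-handed product / % |
|---|---|---|---|---|
| cedar | 0.250 | 49.2 | 49.2 | 0 |
| cedar | 0.667 | 50.1 | 50.3 | 0.2 |
| cedar | 1.33 | 50.3 | 49.9 | 0 |
| cedar | 2.00 | 49.8 | 49.5 | 0 |
| cedar | 3.00 | 50.0 | 50.4 | 0 |
| cedar | 4.00 | 49.3 | 50.3 | 0.4 |
| cedar | 5.00 | 48.2 | 49.6 | 2.0 |
| maple | 0.667 | 50.4 | 49.5 | 0 |
| maple | 1.33 | 45.8 | 49.7 | 2.4 |
| maple | 2.00 | 38.9 | 50.1 | 10.4 |
| maple | 3.00 | 27.6 | 49.6 | 23.2 |
| maple | 4.00 | 18.5 | 49.5 | 31.7 |
| maple | 5.00 | 11.7 | 49.8 | 37.2 |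
| ash | 0.417 | 50.0 | 51.0 | 0 |
| ash | 0.667 | 49.8 | 50.2 | 0.3 |
| ash | 1.33 | 49.7 | 48.9 | 0.7 |
| ash | 2.50 | 42.2 | 49.5 | 8.2 |
| ash | 5.00 | 25.4 | 49.4 | 24.2 |

(scatter of a reading: 0.5 percentage points)

- free catalyst is single-handed; left-handed substrate and right-handed substrate are mirror images of each other, charged as a racemate, each of them at the stated concentration
- an excess is below zero if the other one leads

- part of the left-handed substrate and right-handed substrate charged together that has reacted at 8.0 min
- excess of left-handed product over right-handed product in the product at 8.0 min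
- excess of right-handed substrate over left-handed substrate among what is left of the two at 8.0 min

**Silent start.** You can see this in the runs. In cedar, left-handed product reads 0.4% at 4.00 min, while in maple, with c(partner) at 4.4 mM rather than 1.1 mM, it already reads 2.4% at 1.33 min. So I take it that the partner releases the catalyst, and I read the quiet opening as the time in which the impurity captures what is released, one for one.

**Impurity toll.** For your flask I reckon 33.9% as the impurity toll, c(impurity) over c(precatalyst), the share of the catalyst charged that the impurity takes for good. That reckoning gives no conversion; it says what the catalyst loses.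

**The forecast.** The forecast also has “free catalyst killed by the impurity”. It gives 30.5% reacted, a product excess of 97% and a substrate excess of 42.5%.

**The result.** The flask gives 27.5% reacted, a product excess of 97.6% and a substrate excess of 37.0%, which is 5.5 percentage points below the forecast.

    partner + free catalyst + left-handed substrate → free catalyst + left-handed product (k = 1.11 × 10⁵ /M²/s)
    partner + free catalyst + right-handed substrate → free catalyst + right-handed product (k = 944 /M²/s)
    partner + precatalyst → free catalyst + spent reagent (k = 2.07 /M/s)
    free catalyst ⇌ dormant form (K = 0.610, k = 1.10 /s)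
    free catalyst + impurity → spent catalyst (k = 2.97 × 10⁵ /M/s)

**Toll paid.** At 8.00 min the flask holds spent catalyst at 33.9% of the catalyst charged, which is the toll of 33.9%, with impurity at 0%. Now take the same flask with 5.2 × 10⁻⁵ M of impurity, where the toll comes to 83.9%. That neighbour holds spent catalyst at 83.9% and free catalyst at 2.75% at 8.00 min, and it has reacted 0.995%.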